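The readings were generated by integration on assumed constants.

If the starting material had to be used up in a set time, I needed to know which concentration set the order of its loss, so I began with the two earlier runs.

| setting | alder | elm | epsilon | theta |
|---|---|---|---|---|
| starting material | 0.11 M | 0.11 M | 0.11 M | 0.11 M |
| coupling partner | 0.72 equiv | 1.9 equiv | 0.950 equiv | 2.80 equiv |
| remark | run made earlier | run made earlier |  |  |
| time |  |  | 25 h | 25 h |

| run | time / h | target / % | starting material / % | intermediate / % | isomer of the product A / % |
|---|---|---|---|---|---|
| alder | 0.667 | 0.7 | 98.1 | 1.5 | 0.4 |
| alder | 2.00 | 2.6 | 94.0 | 2.9 | 0.7 |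
| alder | 4.00 | 6.2 | 88.7 | 3.1 | 1.8 |
| alder | 5.00 | 7.4 | 86.9 | 3.4 | 2.3 |
| alder | 8.00 | 11.3 | 80.1 | 4.5 | 3.7 |
| alder | 10.0 | 12.5 | 76.5 | 4.7 | 5.8 |
| alder | 12.0 | 13.8 | 73.7 | 5.4 | 7.1 |
| elm | 0.667 | 1.0 | 94.7 | 3.6 | 0.7 |
| elm | 2.00 | 6.7 | 84.9 | 5.4 | 1.5 |
| elm | 4.00 | 14.6 | 73.4 | 7.6 | 3.8 |
| elm | 5.00 | 17.8 | 67.8 | 7.7 | 5.8 |
| elm | 8.00 | 24.8 | 55.5 | 10.1 | 10.0 |
| elm | 10.0 | 28.0 | 49.5 | 9.7 | 13.6 |
| elm | 12.0 | 30.6 | 43.3 | 9.9 | 15.7 |

(standard deviation of a reading: 0.3 percentage points)

* which of these there is most of at the end, counted by the starting material in it, epsilon (target / isomer of the product A / intermediate / starting material)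
* which of these there is most of at the end, counted by the starting material in it, theta (target / isomer of the product A / intermediate / starting material)
* the largest of these amounts at the end, in percent of the starting material charged, epsilon
* the largest of these amounts at the end, in percent of the starting material charged, theta

- steps thought possible: intermediate <-> isomer of the product A; starting material + coupling partner -> intermediate + by-product; intermediate <-> target; target <-> isomer of the product B
- a reading of target is of its free form alone

In the offered scheme, starting material is consumed in one step, one for one with coupling partner. So I took the rate as k times both concentrations. With e the equivalents of partner, c the starting concentration and a the fraction of starting material left at time t, this integrates to k = ln((e − 1 + a)/(e·a))/((e − 1)·c·t). The last row of elm gave 0.406 /M/h, and this k, the second-order constant of the coupling step, is what I carried forward. The last row of alder, with the partner short, gave 0.404 /M/h, close to elm, so the partner's concentration counted as much as the starting material's.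

But the partner's concentration does not hold still in either new flask. In epsilon the partner is the limiting reagent, so both concentrations fall together. Theta can lose up to a third of its partner, which is too much to treat its loss as pseudo-first-order, so I kept the second-order form there too. With k, I reckoned 49.2% of starting material left in epsilon and 9.04% in theta.

The forecast, also taking the loss as second order, put starting material first in epsilon at 49.6% and target first in theta at 45%, adding: “The target lead is modest.”

Epsilon ended with starting material first at 49.4%, and theta with target first at 41.5%, beside 34.0% of isomer of the product A.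

    intermediate ⇌ isomer of the product A (K = 3.37, k = 6.29 × 10⁻⁵ /s)
    starting material + coupling partner → intermediate + by-product (k = 1.12 × 10⁻⁴ /M/s)
    intermediate ⇌ target (K = 3.20, k = 3.18 × 10⁻⁴ /s)
    target ⇌ isomer of the product B (K = 1.60, k = 7.60 × 10⁻⁷ /s)

The flasks held 49.4% and 9.18% of starting material, against my 49.2% and 9.04%. Theta's target stood above epsilon's, at 41.5% against 23.9%, because of the difference in equivalents of coupling partner. A neighbouring flask kept theta's equivalents and time but started from 0.066 M, and since c stands in the exponent, k gave 21.5% of starting material left. That flask held 21.8% of starting material and 36.5% of target.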